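**Plan**
- Retrosynthesis: the ring B C3'–dienyl bond is cut first (Stille), then O1–C8a of ring C (copper etherification with C4 still a carbinol), then C3–C4 (aldol between a ring B methyl ketone and a ring A aldehyde), and last the C5'–prenyl bond.
- Enabling feature: O1 joins the benzylic C2 carbinol carbon to C8a of ring A. A 1,3-diarylpropane-1,3-diol with a free C2 hydroxyl and a bromine on ring A ortho to the chain therefore closes ring C by C(aryl)–O coupling without touching the C2–O bond.
- Forward: ring A aldehyde 4 (two steps) and ring B ketone 10 (three steps) are joined by aldol addition and the ketone is reduced to diol 12. Ring C, the only ring made, closes in step 8; oxidation at C4, MOM removal and Stille coupling finish.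
- Stereochemistry: C2 (S) comes from catalyst-controlled asymmetric transfer hydrogenation of the ring B aryl ketone (step 7) and is not touched afterwards. The C4 carbinol is a throwaway centre, and the E-diene comes from syn-hydrostannation.

Key step: step 8

Remark: the C4 carbinol centre is carried deliberately as both epimers (3RS in 12, 4RS in 13, left undefined in the SMILES) because step 9 destroys it; 1-(3,5-dibromo-4-hydroxyphenyl)ethanone is taken as the commercial source of ring B.

**Route**

Step 1
Reactants: 1 5-bromoresorcinol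
Product: 3 2-bromo-4,6-dihydroxybenzaldehyde, via iminium chloride 2 (not isolated)
Conditions: POCl3, DMF, MeCN, −15 °C to rt; then H2O, 50 °C
Reagents that add atoms: N,N-dimethylformamide CN(C)C=O; water O
Why: Vilsmeier–Haack formylation, in which the chloroiminium electrophile should attack the carbon para to one hydroxyl and ortho to the other (the carbon next to bromine), as orcinol does, before water hydrolyses the iminium salt to the aldehyde.

Step 2
Reactants: 3 2-bromo-4,6-dihydroxybenzaldehyde
Product: 4 2-bromo-4,6-bis(methoxymethoxy)benzaldehyde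
Conditions: NaH, MOMCl, DMF, 0 °C to rt
Reagents that add atoms: chloromethyl methyl ether COCCl
Why: Williamson etherification of both sodium phenoxides, full deprotonation by NaH breaking the hydrogen bond that otherwise shields the hydroxyl ortho to the formyl group.

Step 3
Reactants: 5 1-(3,5-dibromo-4-hydroxyphenyl)ethanone
Product: 6 1-(3,5-dibromo-4-methoxyphenyl)ethanone
Conditions: MeI, K2CO3, DMF, 40 °C
Reagents that add atoms: iodomethane CI
Why: Williamson O-methylation of the acidic 2,6-dibromophenol with a base too weak to enolise the methyl ketone.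

Step 4
Reactants: 6 1-(3,5-dibromo-4-methoxyphenyl)ethanone
Product: 7 2-(3,5-dibromo-4-methoxyphenyl)-2-methyl-1,3-dioxolane
Conditions: HOCH2CH2OH, TsOH (cat.), toluene, reflux, Dean–Stark
Reagents that add atoms: ethane-1,2-diol OCCO
Why: acid-catalysed ketalisation driven by azeotropic removal of water masks the ketone against the organolithium of step 5.

Step 5
Reactants: 7 2-(3,5-dibromo-4-methoxyphenyl)-2-methyl-1,3-dioxolane; 8 1-bromo-3-methylbut-2-ene
Product: 10 1-[3-bromo-4-methoxy-5-(3-methylbut-2-enyl)phenyl]ethanone, via prenylated dioxolane 9 (not isolated)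
Conditions: n-BuLi (1.0 equiv), THF, −78 °C; CuBr·SMe2; 8, −78 to 0 °C; then 2 M HCl, THF, rt
Reagents that add atoms: water O
Why: a single bromine–lithium exchange next to the methoxy group, transmetalation to monovalent copper and SN2 allylation at the primary carbon of prenyl bromide should give the linear prenyl arene, and the acidic work-up hydrolyses the dioxolane.

Step 6
Reactants: 10 1-[3-bromo-4-methoxy-5-(3-methylbut-2-enyl)phenyl]ethanone; 4 2-bromo-4,6-bis(methoxymethoxy)benzaldehyde
Product: 11 rac-3-[2-bromo-4,6-bis(methoxymethoxy)phenyl]-1-[3-bromo-4-methoxy-5-(3-methylbut-2-enyl)phenyl]-3-hydroxypropan-1-one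
Conditions: LiN(i-Pr)2, THF, −78 °C; then 4, −78 °C; AcOH quench at −78 °C
Reagents that add atoms: none
Why: aldol addition of the kinetic lithium enolate of the methyl ketone to a non-enolisable aldehyde, quenched cold to forestall retro-aldol and dehydration; the new carbinol carbon (later C4) forms as a racemate by design, since step 9 oxidises it.

Step 7
Reactants: 11 rac-3-[2-bromo-4,6-bis(methoxymethoxy)phenyl]-1-[3-bromo-4-methoxy-5-(3-methylbut-2-enyl)phenyl]-3-hydroxypropan-1-one
Product: 12 (1S,3RS)-3-[2-bromo-4,6-bis(methoxymethoxy)phenyl]-1-[3-bromo-4-methoxy-5-(3-methylbut-2-enyl)phenyl]propane-1,3-diol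
Conditions: RuCl[(S,S)-TsDPEN](p-cymene) (2 mol %), HCO2H/Et3N (1:1), CH2Cl2, 30 °C
Reagents that add atoms: none
Why: Noyori-type asymmetric transfer hydrogenation of an aryl alkyl ketone, in which the (S,S)-TsDPEN ruthenium hydride should deliver hydride to the face that gives the (S)-carbinol (later C2), as with acetophenone, under catalyst control for both enantiomers of 11, while the near-neutral formate medium spares the acid-labile ring A carbinol.

Step 8
Reactants: 12 (1S,3RS)-3-[2-bromo-4,6-bis(methoxymethoxy)phenyl]-1-[3-bromo-4-methoxy-5-(3-methylbut-2-enyl)phenyl]propane-1,3-diol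
Product: 13 (2S,4RS)-2-[3-bromo-4-methoxy-5-(3-methylbut-2-enyl)phenyl]-5,7-bis(methoxymethoxy)chroman-4-ol
Conditions: CuI (20 mol %), 3,4,7,8-tetramethyl-1,10-phenanthroline (40 mol %), Cs2CO3, toluene (0.02 M), 110 °C, argon
Reagents that add atoms: none
Why: Ullmann-type intramolecular O-arylation: Cs2CO3 and phenanthroline-bound monovalent copper form the copper alkoxide of the C2 hydroxyl, the tethered ring A C–Br bond adds oxidatively to give a seven-membered cupracycle of trivalent copper, and C(aryl)–O reductive elimination forms O1–C8a. The closest known reaction is the copper-catalysed cyclisation of 1-aryl-3-(2-bromoaryl)propan-1-ols to flavans. Ring C closes as a six-membered ring by attack of the C2 oxygen on the aryl carbon C8a, the only unstrained mode open to the substrate. No stereocentre is created: C2 keeps its S configuration because its C–O bond is never broken, and the C4 carbinol is a spectator in either configuration. The step needs the C2 hydroxyl to win over the C4 hydroxyl and the ring A bromide over the ring B bromide; the C4 oxygen could only close a four-membered ring, and the ring B bromide cannot be reached within the molecule, so moderate dilution should suffice. Working at the diol level removes the retro-aldol and β-elimination pathways that a β-hydroxy ketone would follow with carbonate at 110 °C.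

Step 9
Reactants: 13 (2S,4RS)-2-[3-bromo-4-methoxy-5-(3-methylbut-2-enyl)phenyl]-5,7-bis(methoxymethoxy)chroman-4-ol
Product: 14 (2S)-2-[3-bromo-4-methoxy-5-(3-methylbut-2-enyl)phenyl]-5,7-bis(methoxymethoxy)chroman-4-one
Conditions: (n-Pr)4NRuO4 (5 mol %), NMO, 4 Å MS, CH2Cl2, rt
Reagents that add atoms: none
Why: Ley–Griffith oxidation of the activated benzylic carbinol under neutral conditions should converge both C4 epimers on one ketone, avoiding acid that would ionise C4 and base that would open the flavanone, and leaving the prenyl alkene, the aryl bromide and the MOM ethers alone.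

Step 10
Reactants: 14 (2S)-2-[3-bromo-4-methoxy-5-(3-methylbut-2-enyl)phenyl]-5,7-bis(methoxymethoxy)chroman-4-one
Product: 15 (2S)-2-[3-bromo-4-methoxy-5-(3-methylbut-2-enyl)phenyl]-5,7-dihydroxychroman-4-one
Conditions: 3 M HCl, MeOH, 45 °C
Reagents that add atoms: none
Why: acid-catalysed acetal exchange of the two aryl MOM ethers with methanol, mild enough for the prenyl group flanking the methoxy group and for C2 of the flavanone, which is configurationally labile only under base.

Step 11
Reactants: 16 2-methylbut-1-en-3-yne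
Product: 17 tributyl[(1E)-3-methylbuta-1,3-dienyl]stannane
Conditions: Bu3SnH, PdCl2(PPh3)2 (1 mol %), THF, 0 °C to rt
Reagents that add atoms: tributyltin hydride CCCC[SnH](CCCC)CCCC
Why: palladium-catalysed hydrostannation of the terminal alkyne of a conjugated enyne, where syn addition of Sn–H with tin at the terminal carbon should give the (E)-1-stannyl diene.

Step 12
Reactants: 15 (2S)-2-[3-bromo-4-methoxy-5-(3-methylbut-2-enyl)phenyl]-5,7-dihydroxychroman-4-one; 17 tributyl[(1E)-3-methylbuta-1,3-dienyl]stannane
Product: 18 (2S)-5,7-dihydroxy-2-[4-methoxy-3-[(1E)-3-methylbuta-1,3-dienyl]-5-(3-methylbut-2-enyl)phenyl]chroman-4-one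
Conditions: Pd(PPh3)4 (5 mol %), CuI (10 mol %), DMF, 80 °C, no base, BHT (trace)
Reagents that add atoms: none
Why: Stille coupling by oxidative addition of the ring B C–Br bond to zerovalent palladium, copper-assisted transfer of the dienyl group with retention of the E geometry and reductive elimination, the absence of base keeping the flavanone closed and C2 intact while the free phenols are tolerated.

**Compound list**
1 | 5-bromoresorcinol | Oc1cc(O)cc(Br)c1 | starting material
2 | (2-bromo-4,6-dihydroxybenzylidene)dimethyliminium chloride | C[N+](C)=Cc1c(Br)cc(O)cc1O.[Cl-] | intermediate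
3 | 2-bromo-4,6-dihydroxybenzaldehyde | O=Cc1c(Br)cc(O)cc1O | intermediate
4 | 2-bromo-4,6-bis(methoxymethoxy)benzaldehyde | O=Cc1c(Br)cc(OCOC)cc1OCOC | intermediate
5 | 1-(3,5-dibromo-4-hydroxyphenyl)ethanone | CC(=O)c1cc(Br)c(O)c(Br)c1 | starting material
6 | 1-(3,5-dibromo-4-methoxyphenyl)ethanone | CC(=O)c1cc(Br)c(OC)c(Br)c1 | intermediate
7 | 2-(3,5-dibromo-4-methoxyphenyl)-2-methyl-1,3-dioxolane | CC1(OCCO1)c1cc(Br)c(OC)c(Br)c1 | intermediate
8 | 1-bromo-3-methylbut-2-ene | CC(C)=CCBr | starting material
9 | 2-[3-bromo-4-methoxy-5-(3-methylbut-2-enyl)phenyl]-2-methyl-1,3-dioxolane | CC1(OCCO1)c1cc(Br)c(OC)c(CC=C(C)C)c1 | intermediate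
10 | 1-[3-bromo-4-methoxy-5-(3-methylbut-2-enyl)phenyl]ethanone | CC(=O)c1cc(Br)c(OC)c(CC=C(C)C)c1 | intermediate
11 | rac-3-[2-bromo-4,6-bis(methoxymethoxy)phenyl]-1-[3-bromo-4-methoxy-5-(3-methylbut-2-enyl)phenyl]-3-hydroxypropan-1-one | Brc1cc(C(=O)CC(O)c2c(Br)cc(OCOC)cc2OCOC)cc(CC=C(C)C)c1OC | intermediate
12 | (1S,3RS)-3-[2-bromo-4,6-bis(methoxymethoxy)phenyl]-1-[3-bromo-4-methoxy-5-(3-methylbut-2-enyl)phenyl]propane-1,3-diol (both C3 epimers) | Brc1cc([C@@H](O)CC(O)c2c(Br)cc(OCOC)cc2OCOC)cc(CC=C(C)C)c1OC | intermediate
13 | (2S,4RS)-2-[3-bromo-4-methoxy-5-(3-methylbut-2-enyl)phenyl]-5,7-bis(methoxymethoxy)chroman-4-ol (both C4 epimers) | Brc1cc([C@@H]2CC(O)c3c(OCOC)cc(OCOC)cc3O2)cc(CC=C(C)C)c1OC | intermediate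
14 | (2S)-2-[3-bromo-4-methoxy-5-(3-methylbut-2-enyl)phenyl]-5,7-bis(methoxymethoxy)chroman-4-one | Brc1cc([C@@H]2CC(=O)c3c(OCOC)cc(OCOC)cc3O2)cc(CC=C(C)C)c1OC | intermediate
15 | (2S)-2-[3-bromo-4-methoxy-5-(3-methylbut-2-enyl)phenyl]-5,7-dihydroxychroman-4-one | Brc1cc([C@@H]2CC(=O)c3c(O)cc(O)cc3O2)cc(CC=C(C)C)c1OC | intermediate
16 | 2-methylbut-1-en-3-yne | C=C(C)C#C | starting material
17 | tributyl[(1E)-3-methylbuta-1,3-dienyl]stannane | C=C(C)/C=C/[Sn](CCCC)(CCCC)CCCC | intermediate
18 | (2S)-5,7-dihydroxy-2-[4-methoxy-3-[(1E)-3-methylbuta-1,3-dienyl]-5-(3-methylbut-2-enyl)phenyl]chroman-4-one | C=C(C)/C=C/c1cc([C@@H]2CC(=O)c3c(O)cc(O)cc3O2)cc(CC=C(C)C)c1OC | target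

**Step count and risks**
Total steps: 12. Longest linear sequence: 9 steps (steps 3, 4, 5, 6, 7, 8, 9, 10 and 12, from 5).

Steps most likely to fail:

Step 8. Activation of the ring A C–Br bond by the copper alkoxide may be slow. Protodebromination, copper-mediated oxidation of the benzylic carbinols or intermolecular arylation at the ring B bromide could then take over. The fallback gives ring A a better leaving group. Setting out from 4, copper-catalysed aromatic Finkelstein exchange (NaI, CuI, trans-N,N'-dimethylcyclohexane-1,2-diamine, dioxane, 110 °C) should give 2-iodo-4,6-bis(methoxymethoxy)benzaldehyde F1. Aldol addition of the lithium enolate of 10 under the conditions of step 6 should then give the racemic iodo aldol F2, and transfer hydrogenation as in step 7 the (1S,3RS)-iodo diol F3. With CuI, 1,10-phenanthroline and Cs2CO3 in toluene at 80 °C the C–I bond should react well below the temperature at which the ring B bromide is engaged, and the closure comes back to the route at 13.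

Step 7. Catalyst control may be eroded for the enantiomer of 11 whose β-carbinol is mismatched with the catalyst, and the β-hydroxy ketone may revert by retro-aldol or dehydrate in the amine–formate medium. The fallback removes the free hydroxyl and changes the reductant. From 11, silylation (TBSOTf, 2,6-lutidine, CH2Cl2, −78 °C) should give the tert-butyldimethylsilyl ether F4. Corey–Bakshi–Shibata reduction with (R)-2-methyl-CBS-oxazaborolidine and catecholborane in toluene at −78 °C, where the oxazaborolidine alone decides the face and the prenyl alkene is not hydroborated, should give the (1S)-carbinol silyl ether F5. Bu4NF in THF then removes the silyl group and comes back to the route at 12.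

Step 12. Oxidative addition at the hindered, electron-rich bromide may be slow, while the free phenols protodestannylate the dienylstannane and prolonged heating opens the flavanone to the chalcone with loss of configuration at C2. The fallback installs the diene before the ketone and the phenols exist. From 16, hydroboration with pinacolborane (Cp2Zr(H)Cl cat., Et3N cat.) should give the (E)-dienyl pinacol boronate F6. Suzuki–Miyaura coupling of F6 with 13 (PdCl2(dppf), K3PO4, dioxane/H2O, 80 °C) is safe with base because 13 has no ketone, and should give the dienyl flavan-4-ol F7. Oxidation as in step 9 gives the bis-MOM dienyl flavanone F8. MOM cleavage with ZnBr2 and n-PrSH in CH2Cl2 at 0 °C, which uses no protic acid that could protonate the diene, comes back to the route at 18.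

**Further compounds**
F1 | step 8 | 2-iodo-4,6-bis(methoxymethoxy)benzaldehyde | O=Cc1c(I)cc(OCOC)cc1OCOC
F2 | step 8 | rac-1-[3-bromo-4-methoxy-5-(3-methylbut-2-enyl)phenyl]-3-hydroxy-3-[2-iodo-4,6-bis(methoxymethoxy)phenyl]propan-1-one | Brc1cc(C(=O)CC(O)c2c(I)cc(OCOC)cc2OCOC)cc(CC=C(C)C)c1OC
F3 | step 8 | (1S,3RS)-1-[3-bromo-4-methoxy-5-(3-methylbut-2-enyl)phenyl]-3-[2-iodo-4,6-bis(methoxymethoxy)phenyl]propane-1,3-diol | Brc1cc([C@@H](O)CC(O)c2c(I)cc(OCOC)cc2OCOC)cc(CC=C(C)C)c1OC
F4 | step 7 | rac-3-[2-bromo-4,6-bis(methoxymethoxy)phenyl]-1-[3-bromo-4-methoxy-5-(3-methylbut-2-enyl)phenyl]-3-(tert-butyldimethylsilyloxy)propan-1-one | Brc1cc(C(=O)CC(O[Si](C)(C)C(C)(C)C)c2c(Br)cc(OCOC)cc2OCOC)cc(CC=C(C)C)c1OC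
F5 | step 7 | (1S,3RS)-3-[2-bromo-4,6-bis(methoxymethoxy)phenyl]-1-[3-bromo-4-methoxy-5-(3-methylbut-2-enyl)phenyl]-3-(tert-butyldimethylsilyloxy)propan-1-ol | Brc1cc([C@@H](O)CC(O[Si](C)(C)C(C)(C)C)c2c(Br)cc(OCOC)cc2OCOC)cc(CC=C(C)C)c1OC
F6 | step 12 | 4,4,5,5-tetramethyl-2-[(1E)-3-methylbuta-1,3-dienyl]-1,3,2-dioxaborolane | C=C(C)/C=C/B1OC(C)(C)C(C)(C)O1
F7 | step 12 | (2S,4RS)-2-[4-methoxy-3-[(1E)-3-methylbuta-1,3-dienyl]-5-(3-methylbut-2-enyl)phenyl]-5,7-bis(methoxymethoxy)chroman-4-ol | C=C(C)/C=C/c1cc([C@@H]2CC(O)c3c(OCOC)cc(OCOC)cc3O2)cc(CC=C(C)C)c1OC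
F8 | step 12 | (2S)-2-[4-methoxy-3-[(1E)-3-methylbuta-1,3-dienyl]-5-(3-methylbut-2-enyl)phenyl]-5,7-bis(methoxymethoxy)chroman-4-one | C=C(C)/C=C/c1cc([C@@H]2CC(=O)c3c(OCOC)cc(OCOC)cc3O2)cc(CC=C(C)C)c1OC
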